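How much nucleophile must stand in the flask from the start for the electrophile to reach the asked part reacted within the run?

electrophile 1.0 mM; gas 0.28 mM (held); time 2.5 min

    electrophile + nucleophile → acid set free + product (k1 = 18 M⁻¹ s⁻¹)
    nucleophile + acid set free ⇌ protonated nucleophile, settled at all times (K2 = 20000 M⁻¹)
    acid set free + free base ⇌ salt of the base, settled at all times (K3 = 6300 M⁻¹)
    gas ⇌ free base, rate k4*(csat - [free base]) (k4 = 0.15 s⁻¹, csat = 0.28 mM)
    2 electrophile → homo dimer (k5 = 1.1 M⁻¹ s⁻¹)
    electrophile ⇌ dormant form (K6 = 1.6, k6 = 0.068 s⁻¹)

1. the concentration of nucleophile at which the part of the electrophile that has reacted at 2.5 min is just 95 %, in mM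

- percentages count the electrophile that a species holds: one homo dimer counts as two
- two of one species on the left: rate k times its square, two consumed each time
- at the start none of free base is dissolved
- the amount of nucleophile is what is sought; it is there from the start
- run time (flask): 2.5 min

My own reckoning reads "reacted" as no longer free, so c(electrophile) must reach 5.00 % of its charge, and the dormant form counts as gone. With the main step alone and c(nucleophile) taken as a constant mean, the decay is pseudo-first-order, and that mean comes to 1.11 mM.

Now the dormant form joins. It balances with the electrophile at a relaxation half-life of 0.105 min, much shorter than the run, so the two are treated as one pool, of which a part 0.385 is free. The pool then falls with the constant 6.92 M⁻¹ s⁻¹, and with c(electrophile) at the wanted level it holds 13.0 % of the charge. With 2.04 as the logarithm of that fall, the mean rises to 1.96 mM. This is the required mean nucleophile: the logarithm of the pool's fall over the pool constant times the time. The exchange relaxes at 0.111 s⁻¹, faster than the 0.0354 s⁻¹ of the main step at that mean, but not by much, so the single pool is an approximation.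

Then comes the rest. Each product sets one acid free, and that acid goes to a second nucleophile because binding there outweighs binding to free base; the salt's share is near 4.49 %. The dimer step is slower than the main step, so it is dropped. Each electrophile gone thus takes two nucleophile, and averaged over an exponential fall of the pool this puts the charge above the mean by 1.15 mM. The charge is then 3.11 mM.

The forecast, counting as reacted what has “left both the free and dormant pools”, gives 4.9 mM, above my figure, and the two part on that reading.

The simulation gives 3.06 mM, or 3.06 per electrophile charged. At 0.335 min the main step uses electrophile at 0.60 of the forward rate into the dormant form, slower than that step. At 1.25 min, 57.0 % of the charge is still free, 1.74 mM, against the required mean of 1.96 mM. The flask with twice the electrophile reaches 89.9 %, and for that part the same rule asks a mean of 1.29 mM.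

The rate constants stand for no real mixture; the flask was simulated.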